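## The problem

Kazinol B (16) is a (2S)-flavan. Ring C (O1, C2, C3, C4) is fused to ring A (C4a to C8a), which carries one phenol on C7. C2 holds ring B, a benzene with a single hydrogen that is fused to a 2,2-dimethyl-2H-pyran (ring D) and bears a prenyl group and a free phenol on neighbouring carbons.

The only stereocenter is C2, so its configuration must come from a reagent. Once set it must be kept from ionising, because it is benzylic, oxygen-bound and para to the pyran oxygen of ring B. Ring B is a regiochemical task of its own: five contiguous substituents (the C2 carbon, prenyl, hydroxyl, pyran oxygen, pyran carbon) surround one hydrogen.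

The functional groups are fragile. A prenyl group beside a phenol closes to a chroman in strong acid, the chromene double bond suffers from acid, oxidants and hydrogenation, and the two alkenes exclude hydrogenolytic deprotection.

A gentle closure of ring C is possible because of where O1 sits: on C8a, ortho to the chain-bearing C4a and meta to the C7 oxygen. That is the carbon at which a C8–C8a aryne with an alkoxy group on C7 accepts nucleophiles. A C2 alkoxide held by the C3–C4 tether can reach that carbon and no other, so ring A needs only one oxygen and one halogen at the start, and the C2–O bond is never made or broken after the stereocenter exists.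

## Retrosynthesis

**16 to 15.** Only the two phenol protecting groups are cut. Methoxymethyl (MOM) is chosen for O7 because it survives a lithium amide, withdraws inductively (which polarises the aryne), cannot migrate to a neighbouring carbanion as a silyl group would, and needs no hydrogenolysis. The ring B phenol gets the same group so that one mild acidic step frees both.

**15 to 13 (through 14).** The O1–C8a bond is cut, giving the acyclic bromo alcohol 13. The neighbouring cut, O1–C2, would need a second, differentiated oxygen on ring A and a substitution at a para-alkoxybenzylic carbon, with inversion and a risk of ionisation. A metal-catalysed C–O coupling would cut the same bond but needs the halogen on C8a itself. The aryne route keeps the C2–O bond intact, removes one ring, and takes its bromine from a catalogue aldehyde. The forward reaction must form the C8–C8a aryne 14 regioselectively and add the alkoxide at C8a.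

**13 to 12.** The C2–H bond is cut, leading back to the aryl alkyl ketone 12. Asymmetric transfer hydrogenation is preferred over asymmetric addition of an organometallic to an aldehyde, because the ketone comes directly from aldol chemistry and the catalyst tolerates alkenes and the aryl bromide.

**12 to 11 to 8 + 10.** The C3–C4 bond is cut as the enone double bond of chalcone 11, which splits the molecule into methyl ketone 8 (rings B and D) and aldehyde 10 (ring A). The forward sequence must reduce only the enone C=C in the presence of a chromene alkene, a prenyl alkene and an aryl bromide, which points to copper hydride.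

**10 to 9.** Aldehyde 10 is the MOM ether of commercial 3-bromo-4-hydroxybenzaldehyde (9).

**8 to 7 to 6 to 5 to 4 + 2.** The prenyl C–C bond on ring B is traced to an oxygen-bound 1,1-dimethylallyl group in 6. A [3,3] shift delivers it, with allyl inversion, as a linear prenyl group to the only ortho carbon bearing hydrogen, giving 7 and then its MOM ether 8. Direct C-prenylation or cross-coupling would need a regioselective halogenation or would compete with O-alkylation. Ether 6 comes from propargyl ether 5 by semi-hydrogenation, and 5 from phenol 4 and chloride 2.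

**4 to 3 to 1 + 2.** Ring D is cut at its O–C(Me2) bond and at the bond from the ring B carbon to the pyran CH, giving the aryl propargyl ether 3. Its thermal rearrangement can only go to the single free ortho position. Ether 3 comes from 3,4-dihydroxyacetophenone (1) and chloride 2, and the forward reaction relies on the higher acidity of the hydroxyl para to the acetyl group.

## Roads not taken

**Alternative 1:** Ring A is removed altogether by cutting C4a–C5 and C8–C8a, which leads back to the (6S)-6-aryl δ-lactone A1, whose stereocenter is the future C2.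
- Forward key step: the lithium enolate of A1 adds to an α-silyl vinyl ketone acceptor, and after an alkoxide base the methyl ketone enolate attacks the lactone carbonyl. This gives the cyclohexane-1,3-dione A2 and releases the C2 alkoxide. Condensation of that alcohol onto the adjacent carbonyl and oxidation of the carbocycle to the phenol would finish rings C and A.
- Merits: no aryl halide and no strong amide base near the prenyl CH2; the O1–C8a bond forms by a condensation whose regiochemistry is built in.
- Weak points: the late aromatisation needs an oxidant in a molecule with a chromene alkene, a prenyl group and an electron-rich ring B, all of which the usual dehydrogenating agents attack. The sequence from A1 is also several steps longer than closing ring C on a ready-made arene.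
- Comparison: on base sensitivity this road is better. The chosen plan offsets that with a one-step closure on a bought aromatic ring and no oxidation after the alkenes are in place.

**Alternative 2:** O1–C2 and C3–C4 are cut together, leading to the salicylaldehyde A3 and the cinnamaldehyde A4.
- Forward key step: under a chiral diarylprolinol silyl ether, the phenol of A3 adds to the β-carbon of A4 and the enamine condenses with the aryl aldehyde. The product is the 2H-chromene-3-carbaldehyde A5, with the target's arrangement at C2 (descriptor R, because C3 outranks the aryl group).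
- Merits: ring C and the stereocenter arise in one catalytic step from two aldehydes, with no metal and no strong base. In that respect it is more economical than the condensation, reduction, transfer hydrogenation and cyclisation of the chosen plan.
- Weak points: the formyl carbon is not part of the target and must be excised by decarbonylation. C3=C4 must be saturated beside the chromene alkene of ring D, which is the same kind of double bond. A 2-aryl-2H-chromene can lose its configuration by reversible ring opening. The β-carbon of A4 is flanked by a prenyl group, which should slow the oxa-Michael step. A4 itself needs a two-carbon homologation of a ring B aldehyde.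
- Comparison: the chosen plan has no extraneous carbon to remove, no second chromene alkene to distinguish, and a C2–O bond that stays untouched after the stereocenter is set.

**Alternative 3:** Ring D is made last, by cutting its carbon–carbon bond to ring B and its O–C(Me2) bond. This leads to the catechol flavan A6 and 3-methylbut-2-enal A7.
- Forward key step: the titanium aryloxide of A6 condenses with A7 at the one free position ortho to a phenol, and oxa-6π closure of the ortho-quinone methide gives Kazinol B 7-O-silyl ether A8. Fluoride would then give 16.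
- Merits: the annulation site is unambiguous because the prenyl group blocks the other ortho carbon. The ring B phenol never needs protection, and the final deprotection is fluoride, not acid. That is gentler toward the prenyl phenol than the acidic last step of the chosen plan.
- Weak points: it solves neither ring C nor C2. A6 must still be made as a single enantiomer, with a prenylated catechol carried through the whole sequence. A catechol tends to bind titanium as a chelate and not as the monodentate aryloxide the condensation needs. A free ortho-prenyl phenol meets a Lewis acid, and the catechol is easily oxidised.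
- Comparison: the chosen plan builds ring D first, on the simple acetophenone 1, where the thermal propargyl rearrangement has only one course. This road is an alternative endgame, not an alternative to the key disconnection.

Key step: step 11

Assumption: 3-chloro-3-methylbut-1-yne (2) is bought as such; it is the hydrochlorination product of 2-methylbut-3-yn-2-ol, and making it would add one step.

Step 1
Reactants: 1 3,4-dihydroxyacetophenone; 2 3-chloro-3-methylbut-1-yne
Product: 3 1-[3-hydroxy-4-(2-methylbut-3-yn-2-yloxy)phenyl]ethanone
Conditions: DBU (1.1 equiv), CuCl2·2H2O (1 mol %), MeCN, −5 to 0 °C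
Reagents that add atoms: none
Why: Copper-catalysed propargylic etherification of a phenoxide with a tertiary propargyl chloride (copper acetylide pathway). The hydroxyl para to the acetyl group is much more acidic than its neighbour, so one equivalent of DBU should ionise and alkylate only that oxygen.

Step 2
Reactants: 3 1-[3-hydroxy-4-(2-methylbut-3-yn-2-yloxy)phenyl]ethanone
Product: 4 1-(8-hydroxy-2,2-dimethyl-2H-chromen-6-yl)ethanone
Conditions: PhNEt2, 190 °C
Reagents that add atoms: none
Why: Aryl propargyl ether Claisen rearrangement to the only free ortho carbon, then 1,5-hydrogen shift and oxa-6π electrocyclisation, the standard thermal route to 2,2-dimethyl-2H-chromenes. The other ortho position carries the hydroxyl and is blocked.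

Step 3
Reactants: 4 1-(8-hydroxy-2,2-dimethyl-2H-chromen-6-yl)ethanone; 2 3-chloro-3-methylbut-1-yne
Product: 5 1-[2,2-dimethyl-8-(2-methylbut-3-yn-2-yloxy)-2H-chromen-6-yl]ethanone
Conditions: DBU (1.3 equiv), CuCl2·2H2O (1 mol %), MeCN, 0 °C
Reagents that add atoms: none
Why: The same copper-catalysed propargylic etherification, now on the single remaining phenol.

Step 4
Reactants: 5 1-[2,2-dimethyl-8-(2-methylbut-3-yn-2-yloxy)-2H-chromen-6-yl]ethanone
Product: 6 1-[2,2-dimethyl-8-(2-methylbut-3-en-2-yloxy)-2H-chromen-6-yl]ethanone
Conditions: H2 (1 atm), Pd/CaCO3 poisoned with Pb(OAc)2 (Lindlar catalyst), quinoline, EtOAc, rt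
Reagents that add atoms: none
Why: Lindlar semi-hydrogenation stops a terminal alkyne at the alkene. The poisoned catalyst should leave the cis-disubstituted chromene double bond and the ketone alone.

Step 5
Reactants: 6 1-[2,2-dimethyl-8-(2-methylbut-3-en-2-yloxy)-2H-chromen-6-yl]ethanone
Product: 7 1-[8-hydroxy-2,2-dimethyl-7-(3-methylbut-2-en-1-yl)-2H-chromen-6-yl]ethanone
Conditions: PhNEt2, 150 °C
Reagents that add atoms: none
Why: Aromatic Claisen rearrangement of a 1,1-dimethylallyl aryl ether. The [3,3] shift inverts the allyl unit, so the tertiary ether delivers a linear prenyl group to the only ortho carbon bearing hydrogen, and tautomerisation restores the phenol.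

Step 6
Reactants: 7 1-[8-hydroxy-2,2-dimethyl-7-(3-methylbut-2-en-1-yl)-2H-chromen-6-yl]ethanone
Product: 8 1-[8-(methoxymethoxy)-2,2-dimethyl-7-(3-methylbut-2-en-1-yl)-2H-chromen-6-yl]ethanone
Conditions: MOMCl, iPr2NEt, CH2Cl2, 0 °C to rt
Reagents that add atoms: chloromethyl methyl ether (MOMCl), COCCl
Why: O-Alkylation of a phenol with chloromethyl methyl ether under amine base (Williamson-type). The phenol is meta to the ketone and not hydrogen-bonded to it, so it should alkylate normally.

Step 7
Reactants: 9 3-bromo-4-hydroxybenzaldehyde
Product: 10 3-bromo-4-(methoxymethoxy)benzaldehyde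
Conditions: MOMCl, iPr2NEt, CH2Cl2, 0 °C to rt
Reagents that add atoms: chloromethyl methyl ether (MOMCl), COCCl
Why: The same phenol O-alkylation; the acidic phenol para to the aldehyde reacts cleanly.

Step 8
Reactants: 8 1-[8-(methoxymethoxy)-2,2-dimethyl-7-(3-methylbut-2-en-1-yl)-2H-chromen-6-yl]ethanone; 10 3-bromo-4-(methoxymethoxy)benzaldehyde
Product: 11 (2E)-3-[3-bromo-4-(methoxymethoxy)phenyl]-1-[8-(methoxymethoxy)-2,2-dimethyl-7-(3-methylbut-2-en-1-yl)-2H-chromen-6-yl]prop-2-en-1-one
Conditions: KOH (aq.), EtOH, 0 °C to rt
Reagents that add atoms: none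
Why: Claisen–Schmidt condensation of a methyl ketone with a non-enolisable aldehyde; dehydration of the aldol gives the E enone. MOM ethers, the aryl bromide and both alkenes are inert to hydroxide.

Step 9
Reactants: 11 (2E)-3-[3-bromo-4-(methoxymethoxy)phenyl]-1-[8-(methoxymethoxy)-2,2-dimethyl-7-(3-methylbut-2-en-1-yl)-2H-chromen-6-yl]prop-2-en-1-one
Product: 12 3-[3-bromo-4-(methoxymethoxy)phenyl]-1-[8-(methoxymethoxy)-2,2-dimethyl-7-(3-methylbut-2-en-1-yl)-2H-chromen-6-yl]propan-1-one
Conditions: [(Ph3P)CuH]6 (5 mol %), PhMe2SiH, t-BuOH, PhMe, rt
Reagents that add atoms: none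
Why: Copper hydride conjugate reduction: the phosphine-ligated hydride adds to the β-carbon of the enone, tert-butanol protonates the copper enolate and the silane regenerates the hydride. Unactivated and styrenyl alkenes, the aryl bromide and the saturated ketone should not react.

Step 10
Reactants: 12 3-[3-bromo-4-(methoxymethoxy)phenyl]-1-[8-(methoxymethoxy)-2,2-dimethyl-7-(3-methylbut-2-en-1-yl)-2H-chromen-6-yl]propan-1-one
Product: 13 (1S)-3-[3-bromo-4-(methoxymethoxy)phenyl]-1-[8-(methoxymethoxy)-2,2-dimethyl-7-(3-methylbut-2-en-1-yl)-2H-chromen-6-yl]propan-1-ol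
Conditions: RuCl(p-cymene)[(S,S)-TsDPEN] (2 mol %), HCO2H/Et3N (5:2), EtOAc, 30 °C
Reagents that add atoms: none
Why: Noyori asymmetric transfer hydrogenation of an aryl alkyl ketone. With the (S,S) ligand the hydride goes to the face that gives the S carbinol (the aryl group is recognised by the η6-arene of the catalyst), and formate reduces neither the alkenes nor the aryl bromide.

Step 11
Reactants: 13 (1S)-3-[3-bromo-4-(methoxymethoxy)phenyl]-1-[8-(methoxymethoxy)-2,2-dimethyl-7-(3-methylbut-2-en-1-yl)-2H-chromen-6-yl]propan-1-ol
Product: 15 Kazinol B bis(methoxymethyl) ether [(2S)-7-(methoxymethoxy)-2-[8-(methoxymethoxy)-2,2-dimethyl-7-(3-methylbut-2-en-1-yl)-2H-chromen-6-yl]-3,4-dihydro-2H-chromene], via lithium alkoxide aryne 14 (not isolated)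
Conditions: lithium 2,2,6,6-tetramethylpiperidide (3.2 equiv, from 2,2,6,6-tetramethylpiperidine and n-BuLi), THF (dilute), −78 to 0 °C; then H2O
Reagents that add atoms: none
Why: The first equivalent of amide turns the carbinol into its lithium alkoxide; a second removes the only hydrogen ortho to bromine (on the future C8a, possibly helped by coordination to the nearby alkoxide), and the ortho-bromoaryllithium loses LiBr at once to give the C8–C8a aryne 14. The closest known reaction type is the closure of ω-(3-halophenyl)alkanols to chromans by amide-base aryne generation with intramolecular alkoxide capture, together with the distal (meta) addition of nucleophiles to 3-alkoxyarynes. Ring C closes by a 6-exo-dig attack of O1 on C8a in the plane of the aryne, forming the O1–C8a bond; attack at C8 would need a meta-bridged ring and is geometrically excluded. No stereocenter is created: the C2–O bond is never broken, so the S configuration from step 10 is carried through. The step needs regioselective aryne formation and regioselective addition. The first is secured by the single hydrogen ortho to bromine (metalation next to the MOM oxygen is unproductive and reversible through the amine), the second by the tether and by the inductive pull of the C7 OMOM group, which both send the nucleophile to C8a and leave the carbanion on C8 beside oxygen, where it is protonated by the amine or on quench. A hindered, non-nucleophilic amide is used so that the base does not add to the aryne, and low temperature and short contact spare the doubly activated prenyl CH2.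

Step 12
Reactants: 15 Kazinol B bis(methoxymethyl) ether
Product: 16 Kazinol B [(2S)-2-[8-hydroxy-2,2-dimethyl-7-(3-methylbut-2-en-1-yl)-2H-chromen-6-yl]-3,4-dihydro-2H-chromen-7-ol]
Conditions: aq. HCl (3 M, 5 equiv), MeOH/THF, rt to 40 °C
Reagents that add atoms: none
Why: Acid-catalysed acetal exchange of the two aryl MOM ethers with methanol. Dilute acid at low temperature is chosen so that the freed phenol does not add to the neighbouring prenyl group and C2 does not ionise.

## Compound list

1 | 3,4-dihydroxyacetophenone | CC(=O)c1ccc(O)c(O)c1 | starting material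
2 | 3-chloro-3-methylbut-1-yne | C#CC(C)(C)Cl | starting material
3 | 1-[3-hydroxy-4-(2-methylbut-3-yn-2-yloxy)phenyl]ethanone | CC(=O)c1ccc(OC(C)(C)C#C)c(O)c1 | intermediate
4 | 1-(8-hydroxy-2,2-dimethyl-2H-chromen-6-yl)ethanone | CC(=O)c1cc(O)c2OC(C)(C)C=Cc2c1 | intermediate
5 | 1-[2,2-dimethyl-8-(2-methylbut-3-yn-2-yloxy)-2H-chromen-6-yl]ethanone | CC(=O)c1cc(OC(C)(C)C#C)c2OC(C)(C)C=Cc2c1 | intermediate
6 | 1-[2,2-dimethyl-8-(2-methylbut-3-en-2-yloxy)-2H-chromen-6-yl]ethanone | CC(=O)c1cc(OC(C)(C)C=C)c2OC(C)(C)C=Cc2c1 | intermediate
7 | 1-[8-hydroxy-2,2-dimethyl-7-(3-methylbut-2-en-1-yl)-2H-chromen-6-yl]ethanone | CC(=O)c1cc2C=CC(C)(C)Oc2c(O)c1CC=C(C)C | intermediate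
8 | 1-[8-(methoxymethoxy)-2,2-dimethyl-7-(3-methylbut-2-en-1-yl)-2H-chromen-6-yl]ethanone | CC(=O)c1cc2C=CC(C)(C)Oc2c(OCOC)c1CC=C(C)C | intermediate
9 | 3-bromo-4-hydroxybenzaldehyde | O=Cc1ccc(O)c(Br)c1 | starting material
10 | 3-bromo-4-(methoxymethoxy)benzaldehyde | COCOc1ccc(C=O)cc1Br | intermediate
11 | (2E)-3-[3-bromo-4-(methoxymethoxy)phenyl]-1-[8-(methoxymethoxy)-2,2-dimethyl-7-(3-methylbut-2-en-1-yl)-2H-chromen-6-yl]prop-2-en-1-one | COCOc1ccc(/C=C/C(=O)c2cc3C=CC(C)(C)Oc3c(OCOC)c2CC=C(C)C)cc1Br | intermediate
12 | 3-[3-bromo-4-(methoxymethoxy)phenyl]-1-[8-(methoxymethoxy)-2,2-dimethyl-7-(3-methylbut-2-en-1-yl)-2H-chromen-6-yl]propan-1-one | COCOc1ccc(CCC(=O)c2cc3C=CC(C)(C)Oc3c(OCOC)c2CC=C(C)C)cc1Br | intermediate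
13 | (1S)-3-[3-bromo-4-(methoxymethoxy)phenyl]-1-[8-(methoxymethoxy)-2,2-dimethyl-7-(3-methylbut-2-en-1-yl)-2H-chromen-6-yl]propan-1-ol | CC(C)=CCc1c([C@@H](O)CCc3ccc(OCOC)c(Br)c3)cc2c(c1OCOC)OC(C)(C)C=C2 | intermediate
14 | lithium (1S)-3-[4-(methoxymethoxy)-2,3-didehydrophenyl]-1-[8-(methoxymethoxy)-2,2-dimethyl-7-(3-methylbut-2-en-1-yl)-2H-chromen-6-yl]propan-1-olate (aryne) | CC(C)=CCc1c([C@@H]([O-])CCC3=CC=C(OCOC)C#C3)cc2c(c1OCOC)OC(C)(C)C=C2.[Li+] | intermediate
15 | Kazinol B bis(methoxymethyl) ether, (2S)-7-(methoxymethoxy)-2-[8-(methoxymethoxy)-2,2-dimethyl-7-(3-methylbut-2-en-1-yl)-2H-chromen-6-yl]-3,4-dihydro-2H-chromene | CC(C)=CCc1c([C@@H]2CCc3ccc(OCOC)cc3O2)cc2c(c1OCOC)OC(C)(C)C=C2 | intermediate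
16 | Kazinol B, (2S)-2-[8-hydroxy-2,2-dimethyl-7-(3-methylbut-2-en-1-yl)-2H-chromen-6-yl]-3,4-dihydro-2H-chromen-7-ol | CC(C)=CCc1c([C@@H]2CCc3ccc(O)cc3O2)cc2c(c1O)OC(C)(C)C=C2 | target

## Step count and risk

Total: 12 steps. Longest linear sequence: 11 steps (1 to 16 through steps 1–6 and 8–12); the ring A aldehyde is a one-step branch (step 7).

**Step 11 (key step).** The excess amide may deprotonate the benzylic, allylic prenyl CH2, which on quench would move the double bond into conjugation. The aryne may also be trapped between molecules (by another alkoxide or by the amine) if ring closure is slow. Aryne formation itself may lag if base is held up in reversible metalation beside the MOM oxygen.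
Fallback (sets out from 8, returns at 15): the same O1–C8a bond is made by palladium-catalysed intramolecular C–O coupling, which needs bromine on C8a itself.
- Commercial 2-bromo-4-hydroxybenzaldehyde F1 is converted with MOMCl and iPr2NEt into 2-bromo-4-(methoxymethoxy)benzaldehyde F2.
- F2 is condensed with 8 (KOH, EtOH) to the 2-bromo chalcone F3.
- F3 is reduced with catalytic copper hydride to the 2-bromo dihydrochalcone F4.
- F4 is transfer-hydrogenated as in step 10 to the (1S)-2-bromo alcohol F5.
- Pd(OAc)2 with 2-(di-tert-butylphosphino)-1,1'-binaphthyl and Cs2CO3 in toluene at 70 °C (Buchwald–Hartwig etherification, retention at the carbinol) then closes ring C to 15.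

**Step 1.** Alkylation may not discriminate well enough between the two catechol oxygens, or may go on to the bis-ether, and the free catechol may tie up the copper catalyst.
Fallback (sets out from 2, returns at 4): the second oxygen is differentiated from the start. Commercial 4-hydroxy-3-methoxyacetophenone F6 is etherified with 2 under the conditions of step 1 to 1-[3-methoxy-4-(2-methylbut-3-yn-2-yloxy)phenyl]ethanone F7. Heating as in step 2 gives 1-(8-methoxy-2,2-dimethyl-2H-chromen-6-yl)ethanone F8, and nucleophilic demethylation with NaSEt in DMF at 120 °C gives 4.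

**Step 5.** The tertiary allyl ether may fragment to phenol 4 and isoprene faster than it rearranges to a carbon crowded by the acetyl group.
Fallback (sets out from 4, returns at 7, replacing steps 3–5): 4 is O-allylated (allyl bromide, K2CO3, acetone) to the allyl ether F9. Its Claisen rearrangement (PhNEt2, 190 °C) gives the 7-allyl phenol F10, an allyl ether having no easy fragmentation path. Olefin cross-metathesis of F10 with 2-methylbut-2-ene (second-generation Grubbs catalyst, CH2Cl2, 40 °C) turns allyl into prenyl and gives 7.

**Step 10.** The ortho-prenyl group twists the aryl ketone and may lower both rate and facial selectivity. The mildly acidic medium may also erode the para-alkoxybenzylic carbinol over long reaction times.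
Fallback (sets out from 12, returns at 13): stoichiometric boron hydride delivery under oxazaborolidine control, the Corey–Bakshi–Shibata reduction with (R)-2-methyl-CBS-oxazaborolidine and catecholborane in toluene at −78 °C. This gives the S alcohol by the same large-versus-small differentiation, under non-acidic conditions, and does not hydroborate the alkenes. No new compound is involved.

**Step 12.** Acid may drive addition of the freed ring B phenol to the adjacent prenyl alkene (a second pyran ring), attack the chromene, or ionise C2 with loss of configuration.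
Fallback (sets out from 15, returns at 16): TMSOTf with 2,2'-bipyridyl in CH2Cl2 at 0 °C converts aryl MOM ethers into aryl trimethylsilyl ethers under buffered, aprotic conditions. Kazinol B bis(trimethylsilyl) ether F11 is then hydrolysed with water at rt to 16.

## Further compounds

F1 | step 11 | 2-bromo-4-hydroxybenzaldehyde | O=Cc1ccc(O)cc1Br
F2 | step 11 | 2-bromo-4-(methoxymethoxy)benzaldehyde | COCOc1ccc(C=O)c(Br)c1
F3 | step 11 | (2E)-3-[2-bromo-4-(methoxymethoxy)phenyl]-1-[8-(methoxymethoxy)-2,2-dimethyl-7-(3-methylbut-2-en-1-yl)-2H-chromen-6-yl]prop-2-en-1-one | COCOc1ccc(/C=C/C(=O)c2cc3C=CC(C)(C)Oc3c(OCOC)c2CC=C(C)C)c(Br)c1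
F4 | step 11 | 3-[2-bromo-4-(methoxymethoxy)phenyl]-1-[8-(methoxymethoxy)-2,2-dimethyl-7-(3-methylbut-2-en-1-yl)-2H-chromen-6-yl]propan-1-one | COCOc1ccc(CCC(=O)c2cc3C=CC(C)(C)Oc3c(OCOC)c2CC=C(C)C)c(Br)c1
F5 | step 11 | (1S)-3-[2-bromo-4-(methoxymethoxy)phenyl]-1-[8-(methoxymethoxy)-2,2-dimethyl-7-(3-methylbut-2-en-1-yl)-2H-chromen-6-yl]propan-1-ol | CC(C)=CCc1c([C@@H](O)CCc3ccc(OCOC)cc3Br)cc2c(c1OCOC)OC(C)(C)C=C2
F6 | step 1 | 4-hydroxy-3-methoxyacetophenone | CC(=O)c1ccc(O)c(OC)c1
F7 | step 1 | 1-[3-methoxy-4-(2-methylbut-3-yn-2-yloxy)phenyl]ethanone | CC(=O)c1ccc(OC(C)(C)C#C)c(OC)c1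
F8 | step 1 | 1-(8-methoxy-2,2-dimethyl-2H-chromen-6-yl)ethanone | CC(=O)c1cc(OC)c2OC(C)(C)C=Cc2c1
F9 | step 5 | 1-[2,2-dimethyl-8-(prop-2-en-1-yloxy)-2H-chromen-6-yl]ethanone | CC(=O)c1cc(OCC=C)c2OC(C)(C)C=Cc2c1
F10 | step 5 | 1-[8-hydroxy-2,2-dimethyl-7-(prop-2-en-1-yl)-2H-chromen-6-yl]ethanone | CC(=O)c1cc2C=CC(C)(C)Oc2c(O)c1CC=C
F0 | step 10 | none | none
F11 | step 12 | Kazinol B bis(trimethylsilyl) ether, (2S)-2-[2,2-dimethyl-7-(3-methylbut-2-en-1-yl)-8-(trimethylsilyloxy)-2H-chromen-6-yl]-7-(trimethylsilyloxy)-3,4-dihydro-2H-chromene | CC(C)=CCc1c([C@@H]2CCc3ccc(O[Si](C)(C)C)cc3O2)cc2c(c1O[Si](C)(C)C)OC(C)(C)C=C2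
A1 | alternative 1 | (6S)-6-[8-(methoxymethoxy)-2,2-dimethyl-7-(3-methylbut-2-en-1-yl)-2H-chromen-6-yl]oxan-2-one | O=C1CCC[C@@H](c2cc3C=CC(C)(C)Oc3c(OCOC)c2CC=C(C)C)O1
A2 | alternative 1 | 4-[(3S)-3-hydroxy-3-[8-(methoxymethoxy)-2,2-dimethyl-7-(3-methylbut-2-en-1-yl)-2H-chromen-6-yl]propyl]cyclohexane-1,3-dione (both epimers at the ring carbon) | CC(C)=CCc1c([C@@H](O)CCC3CCC(=O)CC3=O)cc2c(c1OCOC)OC(C)(C)C=C2
A3 | alternative 2 | 4-[(tert-butyldimethylsilyl)oxy]-2-hydroxybenzaldehyde | O=Cc1ccc(O[Si](C)(C)C(C)(C)C)cc1O
A4 | alternative 2 | (2E)-3-[8-[(tert-butyldimethylsilyl)oxy]-2,2-dimethyl-7-(3-methylbut-2-en-1-yl)-2H-chromen-6-yl]prop-2-enal | O=C/C=C/c1cc2C=CC(C)(C)Oc2c(O[Si](C)(C)C(C)(C)C)c1CC=C(C)C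
A5 | alternative 2 | (2R)-7-[(tert-butyldimethylsilyl)oxy]-2-[8-[(tert-butyldimethylsilyl)oxy]-2,2-dimethyl-7-(3-methylbut-2-en-1-yl)-2H-chromen-6-yl]-2H-chromene-3-carbaldehyde | CC(C)=CCc1c([C@@H]2C(C=O)=Cc3ccc(O[Si](C)(C)C(C)(C)C)cc3O2)cc2c(c1O[Si](C)(C)C(C)(C)C)OC(C)(C)C=C2
A6 | alternative 3 | 4-[(2S)-7-[(tert-butyldimethylsilyl)oxy]-3,4-dihydro-2H-chromen-2-yl]-3-(3-methylbut-2-en-1-yl)benzene-1,2-diol | CC(C)=CCc1c([C@@H]2CCc3ccc(O[Si](C)(C)C(C)(C)C)cc3O2)ccc(O)c1O
A7 | alternative 3 | 3-methylbut-2-enal | CC(C)=CC=O
A8 | alternative 3 | Kazinol B 7-O-tert-butyldimethylsilyl ether | CC(C)=CCc1c([C@@H]2CCc3ccc(O[Si](C)(C)C(C)(C)C)cc3O2)cc2c(c1O)OC(C)(C)C=C2
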